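The numbers in the tables were generated by integration with constants of no real substance; the scatter is artificial.

I start with the slope.

| flask | substrate | partner | second reagent | third reagent | temperature | remark | time |
|---|---|---|---|---|---|---|---|
| green | 0.010 M | 0.020 M | 0.011 M | 0.012 M | 5 °C | run made earlier |  |
| violet | 0.010 M | 0.020 M | 0.0055 M | 0.012 M | 20 °C | run made earlier |  |
| blue | 0.010 M | 0.020 M | 0.0083 M | 0.012 M | 5 °C | run made earlier |  |
| amber | 0.020 M | 0.020 M | 0.011 M | 0.012 M | 20 °C | run made earlier |  |
| oak | 0.010 M | 0.0200 M (fed, over 15 min) | 0.0110 M | 0.0120 M | 20 °C | all else is in the flask from the start; the feed brings no volume worth counting | 6.0 h |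
| birch | 0.010 M (fed, over 2.5 h) | 0.0200 M | 0.0110 M | 0.0120 M | 20 °C | all else is in the flask from the start; the feed brings no volume worth counting | 6.0 h |
| larch | 0.010 M | 0.0200 M (fed, over 2.5 h) | 0.0110 M | 0.0120 M | 20 °C | all else is in the flask from the start; the feed brings no volume worth counting | 6.0 h |
| maple | 0.010 M (fed, over 2.5 h) | 0.0200 M | 0.0110 M | 0.0120 M |  | the addition at 0 °C, then warmed to 20 °C; the feed brings no volume worth counting | 6.0 h |
| cedar | 0.010 M (in portions, 5, over 2.5 h) | 0.0200 M | 0.0110 M | 0.0120 M | 20 °C | first portion at the start, last at 2.5 h | 6.0 h |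

| run | time / h | product / % |
|---|---|---|
| green | 1.00 | 0.5 |
| green | 2.00 | 0 |
| green | 3.00 | 1.2 |
| green | 4.00 | 2.5 |
| green | 8.00 | 8.0 |
| green | 12.0 | 14.3 |
| violet | 0.417 | 0.3 |
| violet | 0.667 | 0.4 |
| violet | 1.00 | 1.8 |
| violet | 2.00 | 4.3 |
| violet | 3.00 | 8.0 |
| violet | 5.00 | 16.0 |
| blue | 0.833 | 0.5 |
| blue | 1.33 | 0 |
| blue | 2.00 | 0.5 |
| blue | 4.00 | 1.7 |
| blue | 6.00 | 4.1 |
| blue | 10.0 | 8.7 |
| amber | 0.417 | 0.2 |
| amber | 0.667 | 0.1 |
| amber | 1.33 | 1.9 |
| amber | 2.50 | 8.8 |
| amber | 5.00 | 18.3 |

(scatter of a reading: 0.5 percentage points)

- what is said of product includes idle adduct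
- reactions considered so far: substrate + partner -> intermediate A; second reagent + intermediate A -> intermediate B; third reagent + intermediate B -> product; third reagent + product <-> idle adduct

* the flask that comes out highest in amount of product, in percent of the substrate charged, or "all alike" when all lie within 1.5 percentage points (oak / birch / larch / maple / cedar / all alike)
* product at the end, in percent of the substrate charged, oak
* product at the end, in percent of the substrate charged, birch
* product at the end, in percent of the substrate charged, larch
* product at the end, in percent of the substrate charged, maple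
* product at the end, in percent of the substrate charged, cedar

The earlier runs gain product after a lag (induction period), so I reckon the pace to expect in oak in two ways. Violet gains 8 percentage points between 3.00 h and 5.00 h. Scaled by 2.00 for the second reagent that oak holds, this gives 8 points an hour. Amber already holds oak's second reagent and reads 3.8 points an hour, less.

The two ways part, so I look for the one that cheats. By 5.00 h, the amber reading stands for 0.00366 M of product, more than the 0.00160 M of the violet reading, and both runs started with 0.0120 M of third reagent. So I treat amber's pace as low for oak. The scaled violet figure assumes that third reagent keeps pace, and I treat it as high. I take the mean, 5.9 points an hour, and call it the price of lateness: the product one hour of delay costs at 20 °C with oak's charges.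

Violet's line reaches zero product at a lag of 1.00 h. Oak's partner enters on average 0.125 h late, so my reckoning gives oak 28.8%. Birch's substrate enters on average 1.25 h late. Cedar's evenly spaced portions have the same mean, so I put both flasks 1.12 h later than oak. That costs 6.6 points and leaves 22.2%.

The forecast names oak: “Oak is essentially batch”. It gives oak 29% (25% to 35%), birch 23%, larch 25%, maple 20% and cedar 23.5%. Its birch stands above mine.

The flasks give oak 31.0%, birch 25.2%, larch 26.7%, maple 19.4% and cedar 25.2%, so oak comes out highest.

    substrate + partner → intermediate A (k = 210 M⁻¹ h⁻¹, Ea = 40.0 kJ mol⁻¹)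
    second reagent + intermediate A → intermediate B (k = 21.0 M⁻¹ h⁻¹, Ea = 61.0 kJ mol⁻¹)
    third reagent + intermediate B → product (k = 30.0 M⁻¹ h⁻¹, Ea = 68.0 kJ mol⁻¹)
    third reagent + product ⇌ idle adduct, settled at all times (K = 2800 M⁻¹, ΔH = −18.0 kJ mol⁻¹)
    (constants at 20 °C)

Oak stands 5.8 points above birch, against the 6.6 points I reckoned for birch's delay. In oak at 6.00 h, the half-life of intermediate A by its step with second reagent is 6.3 h, longer than the run. At that time oak's intermediate A holds 42.5%, more than the 31.0% of oak's product.

A flask like oak but with 0.0072 M of third reagent lands outside the forecast's range for oak. If I assume the lag scales inversely with third reagent, it grows by 0.667 h, and the price, carried over unchanged from oak's charges, gives 27.1%. The computed flask gives 21.4%, less than that reckoning and less than the forecast's low end of 25% for oak.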